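**Retrosynthetic overview**
1. The two free hydroxyls (C6–OH and C2'–OH) are carried as benzyl ethers and released last by hydrogenolysis.
2. Ring C is the only ring made. C4 is a lone carbonyl carbon between C4a of the fully substituted A ring and the C3=C2 unit, so the pyranone is cut at C4a–C4, C4–C3 and O1–C2 into an o-iodophenol (I at C4a, OH at C8a), CO (C4) and the B-ring aryl acetylene (C3≡C2).
3. The iodophenol comes from syringaldehyde: O-benzylation, ring bromination, Baeyer–Villiger oxidation, copper-catalysed methoxylation, then iodination of the one remaining ring C–H.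
4. The alkyne comes from 2-hydroxy-6-methoxybenzaldehyde by O-benzylation and Ohira–Bestmann homologation.
5. Ring order: rings A and B are bought as arenes; ring C closes in the carbonylative annulation.

Key step: step 8

Remark: the target SMILES has no stereodescriptor; there is no stereocentre and the C2–C1' axis (flanked by O1 and C3–H) rotates freely, so no stereocontrol is needed.

**Route**

Step 1
Reactants: 1 syringaldehyde (4-hydroxy-3,5-dimethoxybenzaldehyde)
Product: 2 4-(benzyloxy)-3,5-dimethoxybenzaldehyde
Conditions: BnBr, K2CO3, DMF, 60 °C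
Reagents that add atoms: benzyl bromide, BrCc1ccccc1
Why: Williamson ether synthesis, in which the phenoxide (acidified by the para-formyl group) is the only nucleophilic site and displaces bromide from benzyl bromide by SN2.

Step 2
Reactants: 2 4-(benzyloxy)-3,5-dimethoxybenzaldehyde
Product: 3 4-(benzyloxy)-2-bromo-3,5-dimethoxybenzaldehyde
Conditions: NBS (1.05 equiv), MeCN, rt to 50 °C, dark
Reagents that add atoms: N-bromosuccinimide, O=C1CCC(=O)N1Br
Why: Electrophilic aromatic bromination (SEAr) at one of the two equivalent free positions, each ortho and para to a methoxy group, with the formyl group and the first bromine deactivating the ring enough that a second bromination should not follow.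

Step 3
Reactants: 3 4-(benzyloxy)-2-bromo-3,5-dimethoxybenzaldehyde
Product: 5 4-(benzyloxy)-2-bromo-3,5-dimethoxyphenol, via aryl formate 4 (not isolated)
Conditions: mCPBA, CH2Cl2, 0 °C to rt; then K2CO3 (cat.), MeOH, rt
Reagents that add atoms: meta-chloroperoxybenzoic acid (mCPBA), O=C(OO)c1cccc(Cl)c1
Why: Baeyer–Villiger oxidation, in which the electron-rich aryl group (para-benzyloxy) migrates in preference to hydride to give formate 4, which mild methanolysis converts to the phenol without touching the aryl bromide or the benzyl ether.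

Step 4
Reactants: 5 4-(benzyloxy)-2-bromo-3,5-dimethoxyphenol
Product: 6 4-(benzyloxy)-2,3,5-trimethoxyphenol
Conditions: NaOMe (6 equiv), CuBr (20 mol %), DMF–MeOH, 110 °C, N2; then aq. HCl
Reagents that add atoms: sodium methoxide, [Na+].[O-]C
Why: Ullmann-type copper(I)-catalysed methoxylation of an aryl bromide, a reaction class routinely run on ortho-bromophenoxides, with the benzyl ether inert to methoxide and air excluded to protect the electron-rich phenoxide.

Step 5
Reactants: 6 4-(benzyloxy)-2,3,5-trimethoxyphenol
Product: 7 4-(benzyloxy)-6-iodo-2,3,5-trimethoxyphenol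
Conditions: NIS (1.05 equiv), CH2Cl2 (dry), −20 to 0 °C, dark
Reagents that add atoms: N-iodosuccinimide, O=C1CCC(=O)N1I
Why: Electrophilic aromatic iodination (SEAr) ortho to the free hydroxyl at the only ring carbon that still bears hydrogen, so the site is unambiguous, with low temperature and dry conditions limiting oxidation of the para-alkoxyphenol.

Step 6
Reactants: 8 2-hydroxy-6-methoxybenzaldehyde
Product: 9 2-(benzyloxy)-6-methoxybenzaldehyde
Conditions: BnBr, K2CO3, DMF, 60 °C
Reagents that add atoms: benzyl bromide, BrCc1ccccc1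
Why: Williamson ether synthesis, in which carbonate breaks the intramolecular hydrogen bond to the formyl group and the phenoxide is benzylated by SN2.

Step 7
Reactants: 9 2-(benzyloxy)-6-methoxybenzaldehyde
Product: 10 1-(benzyloxy)-2-ethynyl-3-methoxybenzene
Conditions: dimethyl (1-diazo-2-oxopropyl)phosphonate, K2CO3, MeOH, 0 °C to rt
Reagents that add atoms: dimethyl (1-diazo-2-oxopropyl)phosphonate, CC(=O)C(=[N+]=[N-])P(=O)(OC)OC
Why: Ohira–Bestmann (Seyferth–Gilbert) homologation, in which methoxide deacetylates the reagent to the diazomethylphosphonate anion, whose Horner–Wadsworth–Emmons-type addition to the non-enolisable aldehyde gives a diazoalkene that loses N2 and rearranges by 1,2-hydride shift to the terminal alkyne, the benzyl ether being inert.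

Step 8
Reactants: 7 4-(benzyloxy)-6-iodo-2,3,5-trimethoxyphenol; 10 1-(benzyloxy)-2-ethynyl-3-methoxybenzene; 11 carbon monoxide
Product: 14 6-(benzyloxy)-2-[2-(benzyloxy)-6-methoxyphenyl]-5,7,8-trimethoxy-4H-chromen-4-one, via o-hydroxyaryl ynone 12 (not isolated), via enaminone 13 (not isolated)
Conditions: PdCl2(dppf) (5 mol %), CO (20 bar), Et2NH, 120 °C, autoclave
Reagents that add atoms: none
Why: Pd(0) should insert into the C4a–I bond of 7, CO insertion gives the aroyl-palladium species, and amine-assisted transfer of the acetylide of 10 followed by reductive elimination forms C4a–C4 and C4–C3 in ynone 12 (a carbonylative Sonogashira coupling, run copper-free so that CO insertion outruns direct alkynylation). Diethylamine then adds to the ynone at C2 to give enaminone 13, and the ortho hydroxyl displaces the amine by addition–elimination, forming O1–C2. The closest known reaction type is the palladium-catalysed carbonylative annulation of o-iodophenols with terminal aryl acetylenes to flavones in a secondary amine. Ring C closes in the 6-endo-dig sense with respect to the ynone (6-endo-trig addition–elimination on 13, whose drawn E geometry is not decisive because C2 becomes tetrahedral during the exchange), and no stereocentre is created. The selectivity needed is 6-endo (flavone) over 5-exo (aurone) closure, secured by routing the closure through the β-amino enone whose electrophilic carbon is C2; the annulation site on ring A is fixed because iodine sits on the only carbon of 6 that carried hydrogen. High CO pressure and the bidentate dppf ligand are chosen to favour oxidative addition and CO insertion at the electron-rich, doubly ortho-substituted iodide over amine capture of the aroyl-palladium species.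

Step 9
Reactants: 14 6-(benzyloxy)-2-[2-(benzyloxy)-6-methoxyphenyl]-5,7,8-trimethoxy-4H-chromen-4-one
Product: 15 6-hydroxy-2-(2-hydroxy-6-methoxyphenyl)-5,7,8-trimethoxy-4H-chromen-4-one (6,2'-dihydroxy-5,7,8,6'-tetramethoxyflavone)
Conditions: H2 (1 atm), 10% Pd/C, EtOAc–MeOH, rt, stopped at full conversion
Reagents that add atoms: none
Why: Catalytic hydrogenolysis of both benzyl aryl ethers, with the C2=C3 bond, part of the vinylogous-ester (γ-pyrone) system, expected to resist reduction at 1 atm and room temperature and the methyl ethers untouched.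

**Compound list**
1 | syringaldehyde (4-hydroxy-3,5-dimethoxybenzaldehyde) | COc1cc(C=O)cc(OC)c1O | starting material
2 | 4-(benzyloxy)-3,5-dimethoxybenzaldehyde | COc1cc(C=O)cc(OC)c1OCc1ccccc1 | intermediate
3 | 4-(benzyloxy)-2-bromo-3,5-dimethoxybenzaldehyde | COc1cc(C=O)c(Br)c(OC)c1OCc1ccccc1 | intermediate
4 | 4-(benzyloxy)-2-bromo-3,5-dimethoxyphenyl formate | COc1cc(OC=O)c(Br)c(OC)c1OCc1ccccc1 | intermediate
5 | 4-(benzyloxy)-2-bromo-3,5-dimethoxyphenol | COc1cc(O)c(Br)c(OC)c1OCc1ccccc1 | intermediate
6 | 4-(benzyloxy)-2,3,5-trimethoxyphenol | Oc1cc(OC)c(OCc2ccccc2)c(OC)c1OC | intermediate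
7 | 4-(benzyloxy)-6-iodo-2,3,5-trimethoxyphenol | Oc1c(I)c(OC)c(OCc2ccccc2)c(OC)c1OC | intermediate
8 | 2-hydroxy-6-methoxybenzaldehyde | COc1cccc(O)c1C=O | starting material
9 | 2-(benzyloxy)-6-methoxybenzaldehyde | COc1cccc(OCc2ccccc2)c1C=O | intermediate
10 | 1-(benzyloxy)-2-ethynyl-3-methoxybenzene | COc1cccc(OCc2ccccc2)c1C#C | intermediate
11 | carbon monoxide | [C-]#[O+] | starting material
12 | 1-[3-(benzyloxy)-6-hydroxy-2,4,5-trimethoxyphenyl]-3-[2-(benzyloxy)-6-methoxyphenyl]prop-2-yn-1-one | O=C(C#Cc1c(OC)cccc1OCc1ccccc1)c1c(O)c(OC)c(OC)c(OCc2ccccc2)c1OC | intermediate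
13 | (E)-1-[3-(benzyloxy)-6-hydroxy-2,4,5-trimethoxyphenyl]-3-[2-(benzyloxy)-6-methoxyphenyl]-3-(diethylamino)prop-2-en-1-one | CCN(CC)/C(=C/C(=O)c1c(O)c(OC)c(OC)c(OCc2ccccc2)c1OC)c1c(OC)cccc1OCc1ccccc1 | intermediate
14 | 6-(benzyloxy)-2-[2-(benzyloxy)-6-methoxyphenyl]-5,7,8-trimethoxy-4H-chromen-4-one | COc1cccc(OCc2ccccc2)c1-c1cc(=O)c2c(OC)c(OCc3ccccc3)c(OC)c(OC)c2o1 | intermediate
15 | 6-hydroxy-2-(2-hydroxy-6-methoxyphenyl)-5,7,8-trimethoxy-4H-chromen-4-one (6,2'-dihydroxy-5,7,8,6'-tetramethoxyflavone) | COc1cccc(O)c1-c1cc(=O)c2c(OC)c(O)c(OC)c(OC)c2o1 | target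

**Step count**
Total steps: 9. Longest linear sequence: 7 steps (steps 1–5, 8, 9); the alkyne branch (steps 6–7) joins at step 8.

**Steps most likely to fail**

Step 8 (carbonylative annulation). The aroyl-palladium intermediate may be captured by diethylamine (aminocarbonylation). CO-free alkynylation followed by closure to a 2-arylbenzofuran may compete. Oxidative addition into the doubly ortho-flanked, electron-rich C–I bond may be slow, and closure may go 5-exo. The fallback sets out from 7 and 9 and returns at 14, building ring C by the chalcone route instead. Iodine–lithium exchange on the phenoxide of 7 (NaH, then t-BuLi, THF, −78 °C) and acylation with N-methoxy-N-methylacetamide should give 1-[3-(benzyloxy)-6-hydroxy-2,4,5-trimethoxyphenyl]ethan-1-one F1. Claisen–Schmidt condensation of F1 with aldehyde 9 (KOH, EtOH, rt) should give (E)-1-[3-(benzyloxy)-6-hydroxy-2,4,5-trimethoxyphenyl]-3-[2-(benzyloxy)-6-methoxyphenyl]prop-2-en-1-one F2. Oxidative cyclisation of F2 (cat. I2, DMSO, 130 °C: oxa-Michael closure, then dehydrogenation) should give 14.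

Step 4 (copper-catalysed methoxylation). Protodebromination through reduction of the aryl-copper intermediate, or oxidative degradation of the electron-rich phenoxide at high temperature, may consume the substrate. The fallback sets out from 5 and returns at 6, installing the oxygen by lithiation–borylation–oxidation. Protection (MOMCl, i-Pr2NEt, CH2Cl2) should give 2-(benzyloxy)-4-bromo-1,3-dimethoxy-5-(methoxymethoxy)benzene F3. Bromine–lithium exchange (n-BuLi, THF, −78 °C), borylation with B(OMe)3 and oxidation (H2O2, NaOH) should give 3-(benzyloxy)-2,4-dimethoxy-6-(methoxymethoxy)phenol F4. Methylation (MeI, K2CO3, acetone) should give 2-(benzyloxy)-1,3,4-trimethoxy-5-(methoxymethoxy)benzene F5, and acid methanolysis of the acetal (HCl, MeOH, rt) returns 6.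

Step 5 (iodination). Oxidation of the para-alkoxyphenol (loss of the benzyl group and quinone formation) may outrun C–iodination. The fallback sets out from 6 and returns at 7, iodinating a masked, non-oxidisable phenol. Acetylation (Ac2O, pyridine) should give 4-(benzyloxy)-2,3,5-trimethoxyphenyl acetate F6. Iodination at the single ring C–H (NIS, cat. TFA, MeCN) should give 4-(benzyloxy)-6-iodo-2,3,5-trimethoxyphenyl acetate F7, and methanolysis (K2CO3, MeOH) returns 7.

**Further compounds**
F1 | step 8 | 1-[3-(benzyloxy)-6-hydroxy-2,4,5-trimethoxyphenyl]ethan-1-one | CC(=O)c1c(O)c(OC)c(OC)c(OCc2ccccc2)c1OC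
F2 | step 8 | (E)-1-[3-(benzyloxy)-6-hydroxy-2,4,5-trimethoxyphenyl]-3-[2-(benzyloxy)-6-methoxyphenyl]prop-2-en-1-one | O=C(/C=C/c1c(OC)cccc1OCc1ccccc1)c1c(O)c(OC)c(OC)c(OCc2ccccc2)c1OC
F3 | step 4 | 2-(benzyloxy)-4-bromo-1,3-dimethoxy-5-(methoxymethoxy)benzene | COCOc1cc(OC)c(OCc2ccccc2)c(OC)c1Br
F4 | step 4 | 3-(benzyloxy)-2,4-dimethoxy-6-(methoxymethoxy)phenol | COCOc1cc(OC)c(OCc2ccccc2)c(OC)c1O
F5 | step 4 | 2-(benzyloxy)-1,3,4-trimethoxy-5-(methoxymethoxy)benzene | COCOc1cc(OC)c(OCc2ccccc2)c(OC)c1OC
F6 | step 5 | 4-(benzyloxy)-2,3,5-trimethoxyphenyl acetate | CC(=O)Oc1cc(OC)c(OCc2ccccc2)c(OC)c1OC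
F7 | step 5 | 4-(benzyloxy)-6-iodo-2,3,5-trimethoxyphenyl acetate | CC(=O)Oc1c(I)c(OC)c(OCc2ccccc2)c(OC)c1OC
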